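**Plan**

- Numbering follows the cyclopenta[c]pyran core (C1, O2, C3, C4, C4a, C5–C7, C7a; coumarin atoms primed). Retrosynthetic cuts, in order: the acyl C–C bond at C3 (alkenyl Grignard on a C3 ester); C1–C3' together with the ring bond O2–C1; then C1–C4 and C4a–C7a (a [2+2] pair) and C4=C4a (Wittig), back to (S)-citronellal.
- Enabling feature: O2 is the carbonyl oxygen of the 1,2-dicarbonyl unit at C3 and sits on C1, an acetal-level carbon. C1 (oxygen-stabilised cation) and O2–C3=C4 (keto ester enolate) are the two ends of a 1,4-dipole. Its carbon-closed form is the 2-acetoxy-1-acyl cyclobutane C1–C4–C4a–C7a; its oxygen-closed form is the six-membered enol ether ring.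
- Forward order: the enol acetate and the keto ester enone are set on the citronellal chain; a photochemical [2+2] closes the cyclopentane and the cyclobutane; a Lewis acid then expands the four-membered ring by C3 and O2 to the dihydropyran, and the C1 oxocarbenium ion released in the same flask is arylated by 4-hydroxy-5-methylcoumarin; ester-to-ketone conversion ends the route.
- Stereochemistry: C7 comes from (S)-citronellal; C4a and C7a (cis fusion, methyl on the convex face) from 1,2-induction in the [2+2]; C1 from convex-face attack on the bicyclic oxocarbenium ion.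

Key step: step 7

Assumption: the enol acetate geometry and the configurations of the two cyclobutane carbons that carry acetate and acyl are immaterial, because both carbons become trigonal again in step 7; compounds 2, 3, 7 and 8 are carried as these mixtures.

**Step 1**
Reactants: 1 (S)-citronellal
Product: 2 (3S)-3,7-dimethylocta-1,6-dien-1-yl acetate (E/Z mixture at C1=C2)
Conditions: Ac2O, KOAc, Et3N, 120 °C
Reagents that add atoms: acetic anhydride, CC(=O)OC(C)=O
Why: Enol acetylation of an aldehyde (O-acylation of the enolate), which can enolise only towards C2 and therefore leaves the C3 stereocenter untouched.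

**Step 2**
Reactants: 2 (3S)-3,7-dimethylocta-1,6-dien-1-yl acetate
Product: 3 (3S)-3-methyl-6-oxohex-1-en-1-yl acetate
Conditions: O3, CH2Cl2, −78 °C (Sudan Red 7B end point); then PPh3, −78 °C → rt
Reagents that add atoms: ozone, [O-][O+]=O
Why: Chemoselective ozonolysis with reductive work-up, since the electron-rich trisubstituted alkene should react with ozone far faster than the acetoxy-deactivated enol ester double bond.

**Step 3**
Reactants: 4 ethyl 3-bromo-2-oxobutanoate
Product: 6 ethyl 2-oxo-3-(triphenyl-λ5-phosphanylidene)butanoate, via phosphonium bromide 5 (not isolated)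
Conditions: PPh3, PhMe, 50 °C; then aq. Na2CO3, CH2Cl2, rt
Reagents that add atoms: triphenylphosphine, c1ccc(cc1)P(c1ccccc1)c1ccccc1
Why: Alkylation of triphenylphosphine by the α-bromo ketone and deprotonation of the acidic phosphonium salt, the standard preparation of keto-stabilised Wittig ylides.

**Step 4**
Reactants: 3 (3S)-3-methyl-6-oxohex-1-en-1-yl acetate; 6 ethyl 2-oxo-3-(triphenyl-λ5-phosphanylidene)butanoate
Product: 7 ethyl (3E,6S)-8-acetoxy-3,6-dimethyl-2-oxoocta-3,7-dienoate (E/Z mixture at C7=C8)
Conditions: PhMe, 60 °C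
Reagents that add atoms: none
Why: Wittig olefination of an unhindered aliphatic aldehyde with a stabilised ylide, E-selective under thermodynamic control (the geometry is lost again in step 5) and run below the temperature at which the enol acetate could add thermally to the keto ester.

**Step 5**
Reactants: 7 ethyl (3E,6S)-8-acetoxy-3,6-dimethyl-2-oxoocta-3,7-dienoate
Product: 8 ethyl 2-[(1R,2S,5S)-7-acetoxy-2,6-dimethylbicyclo[3.2.0]heptan-6-yl]-2-oxoacetate (cis-fused; C2 methyl on the face of the bridgehead hydrogens; epimers at C6 and C7)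
Conditions: hν (365 nm), degassed MeCN (0.01 M), rt
Reagents that add atoms: none
Why: Intramolecular enone–alkene [2+2] photocycloaddition with an enol acetate partner (the cycloaddition half of a de Mayo-type sequence): the excited enone should close C4a–C7a first (rule of five) and the 1,4-biradical then collapses C1–C4, the four-membered ring enforcing cis fusion and the C7 methyl, pseudo-equatorial in the chair-like 5-exo transition state, ending trans to C1, which sets C4a and C7a relative to C7.

**Step 6**
Reactants: 9 1-(2-hydroxy-6-methylphenyl)ethanone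
Product: 10 4-hydroxy-5-methylcoumarin
Conditions: NaH, (EtO)2CO, PhMe, 110 °C; then aq. HCl
Reagents that add atoms: diethyl carbonate, CCOC(=O)OCC
Why: Claisen-type C-ethoxycarbonylation of the ketone enolate by diethyl carbonate followed by lactonisation onto the phenoxide, the standard route to 4-hydroxycoumarins.

**Step 7**
Reactants: 8 ethyl 2-[(1R,2S,5S)-7-acetoxy-2,6-dimethylbicyclo[3.2.0]heptan-6-yl]-2-oxoacetate; 10 4-hydroxy-5-methylcoumarin
Product: 12 ethyl (1R,4aS,7S,7aR)-1-(4-hydroxy-5-methyl-2-oxo-2H-chromen-3-yl)-4,7-dimethyl-1,4a,5,6,7,7a-hexahydrocyclopenta[c]pyran-3-carboxylate, via anomeric acetate 11 (not isolated)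
Conditions: Sc(OTf)3 (10 mol %), MeCN/CH2Cl2, 4 Å MS, 0 °C → rt
Reagents that add atoms: none
Why: Proposed new method: chelation of Sc(OTf)3 to the 1,2-dicarbonyl unit of 8 should trigger push–pull heterolysis of the strained C1–C4 bond (acetoxy-stabilised carbenium ion at C1, chelated keto ester enolate at C3/C4), and the enolate oxygen then recloses on C1 in a 6-(enolendo)-exo-trig O-alkylation, so that the cyclobutane C1–C4–C4a–C7a grows by C3 and O2 into the dihydropyran 11 (a formal 1,3 shift of C1 from carbon to oxygen). The anomeric acetate of 11 should ionise under the same catalyst to the cyclic oxocarbenium ion, which is captured by C3' of 10 in a Friedel–Crafts-type C-glycosylation with loss of acetic acid. The closest known reaction types are the Lewis-acid ring opening and formal [4+2] annulation of alkoxy-substituted donor–acceptor cyclobutanes, the Cloke–Wilson rearrangement of acylcyclopropanes to dihydrofurans, and the C-arylation of glycosyl acetates; an acyloxy donor, a single chelating keto ester acceptor and arylation in the same flask have not been combined. The only new stereocenter, C1, is set by attack of the coumarin on the convex face of the cis-fused oxocarbenium ion, anti to the C7a–C7 bond, and the same isomer should be favoured thermodynamically if the C1–O2 bond reopens; C4a, C7 and C7a keep their configuration because no carbonyl compound enolisable at C7a is set free. The step needs C1–C4 cleavage and not ionisation of the C1–OAc bond (secured by chelation of the Lewis acid at the keto ester), oxygen and not carbon reclosure of the dipole (carbon closure only regenerates strained 8), and C- and not O-arylation of 10 (an O-linked acetal reionises, the C-linked product should not).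

**Step 8**
Reactants: 12 ethyl (1R,4aS,7S,7aR)-1-(4-hydroxy-5-methyl-2-oxo-2H-chromen-3-yl)-4,7-dimethyl-1,4a,5,6,7,7a-hexahydrocyclopenta[c]pyran-3-carboxylate
Product: 14 3-[(1R,4aS,7S,7aR)-4,7-dimethyl-3-(3-methylbut-2-enoyl)-1,4a,5,6,7,7a-hexahydrocyclopenta[c]pyran-1-yl]-4-hydroxy-5-methyl-2H-chromen-2-one (target), via Weinreb amide 13 (not isolated)
Conditions: MeNH(OMe)·HCl, i-PrMgCl, THF, −20 → 0 °C; then Me2C=CHMgBr, 0 °C → rt; aq. NH4Cl
Reagents that add atoms: 2-methylprop-1-enylmagnesium bromide, CC(C)=C[Mg]Br; N,O-dimethylhydroxylamine hydrochloride, CNOC.Cl (its atoms stay only in intermediate 13)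
Why: One-pot Weinreb ketone synthesis, in which the chloromagnesium amide converts the ester into the N-methoxy-N-methylamide and the chelated tetrahedral adduct of that amide with the alkenyl Grignard reagent cannot over-add, while the coumarin is masked in the flask as its unreactive magnesium enolate and no stereocenter is touched.

**Compound list**

1 | (S)-citronellal, (3S)-3,7-dimethyloct-6-enal | O=CC[C@@H](C)CCC=C(C)C | starting material
2 | (3S)-3,7-dimethylocta-1,6-dien-1-yl acetate (E/Z mixture) | CC(=O)OC=C[C@@H](C)CCC=C(C)C | intermediate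
3 | (3S)-3-methyl-6-oxohex-1-en-1-yl acetate (E/Z mixture) | CC(=O)OC=C[C@@H](C)CCC=O | intermediate
4 | ethyl 3-bromo-2-oxobutanoate (racemic) | CCOC(=O)C(=O)C(C)Br | starting material
5 | (4-ethoxy-3,4-dioxobutan-2-yl)triphenylphosphonium bromide | CCOC(=O)C(=O)C(C)[P+](c1ccccc1)(c1ccccc1)c1ccccc1.[Br-] | intermediate
6 | ethyl 2-oxo-3-(triphenyl-λ5-phosphanylidene)butanoate | CCOC(=O)C(=O)C(C)=P(c1ccccc1)(c1ccccc1)c1ccccc1 | intermediate
7 | ethyl (3E,6S)-8-acetoxy-3,6-dimethyl-2-oxoocta-3,7-dienoate (E/Z mixture at C7=C8) | CC(=O)OC=C[C@@H](C)CC/C=C(\C)C(=O)C(=O)OCC | intermediate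
8 | ethyl 2-[(1R,2S,5S)-7-acetoxy-2,6-dimethylbicyclo[3.2.0]heptan-6-yl]-2-oxoacetate (epimers at C6 and C7) | CCOC(=O)C(=O)C1(C)[C@H]2CC[C@H](C)[C@H]2C1OC(C)=O | intermediate
9 | 1-(2-hydroxy-6-methylphenyl)ethanone | CC(=O)c1c(C)cccc1O | starting material
10 | 4-hydroxy-5-methylcoumarin, 4-hydroxy-5-methyl-2H-chromen-2-one | Cc1cccc2oc(=O)cc(O)c12 | intermediate
11 | ethyl (4aS,7S,7aR)-1-acetoxy-4,7-dimethyl-1,4a,5,6,7,7a-hexahydrocyclopenta[c]pyran-3-carboxylate (anomers) | CCOC(=O)C1=C(C)[C@H]2CC[C@H](C)[C@H]2C(OC(C)=O)O1 | intermediate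
12 | ethyl (1R,4aS,7S,7aR)-1-(4-hydroxy-5-methyl-2-oxo-2H-chromen-3-yl)-4,7-dimethyl-1,4a,5,6,7,7a-hexahydrocyclopenta[c]pyran-3-carboxylate | CCOC(=O)C1=C(C)[C@H]2CC[C@H](C)[C@H]2[C@H](c2c(O)c3c(C)cccc3oc2=O)O1 | intermediate
13 | (1R,4aS,7S,7aR)-1-(4-hydroxy-5-methyl-2-oxo-2H-chromen-3-yl)-N-methoxy-N,4,7-trimethyl-1,4a,5,6,7,7a-hexahydrocyclopenta[c]pyran-3-carboxamide | CON(C)C(=O)C1=C(C)[C@H]2CC[C@H](C)[C@H]2[C@H](c2c(O)c3c(C)cccc3oc2=O)O1 | intermediate
14 | 3-[(1R,4aS,7S,7aR)-4,7-dimethyl-3-(3-methylbut-2-enoyl)-1,4a,5,6,7,7a-hexahydrocyclopenta[c]pyran-1-yl]-4-hydroxy-5-methyl-2H-chromen-2-one | CC(C)=CC(=O)C1=C(C)[C@H]2CC[C@H](C)[C@H]2[C@H](c2c(O)c3c(C)cccc3oc2=O)O1 | target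

**Step count**

Total steps: 8. Longest linear sequence: 6 steps (1, 2, 4, 5, 7, 8) from (S)-citronellal.

**Steps most likely to fail**

Step 7 (ring expansion with arylation). The acetoxy group may be too weak a donor for the C1–C4 bond to break. The Lewis acid may instead ionise the C–OAc bond and start cyclobutyl cation rearrangements. The product may reopen at C1 and take up a second coumarin. The fallback uses known chemistry and runs from 8 back to 12. K2CO3 in EtOH at 0 °C removes the acetate to give the cyclobutanol ethyl 2-[(1R,2S,5S)-7-hydroxy-2,6-dimethylbicyclo[3.2.0]heptan-6-yl]-2-oxoacetate F1. Its strain-driven retro-aldol cleavage (the fragmentation half of the de Mayo sequence) opens the C1–C4 bond to the keto aldehyde ethyl 3-[(1S,2R,3S)-2-formyl-3-methylcyclopentyl]-2-oxobutanoate F2. This closes through its enol to the lactol ethyl (4aS,7S,7aR)-1-hydroxy-4,7-dimethyl-1,4a,5,6,7,7a-hexahydrocyclopenta[c]pyran-3-carboxylate F3. The lactol is then condensed with 10 under catalytic TsOH in MeCN (acid-catalysed C3-alkylation of a 4-hydroxycoumarin by a lactol) to give 12.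

Step 5 ([2+2] photocycloaddition). The excited keto ester may only isomerise about its C=C bond, may react at the ketone carbonyl (oxetane formation, hydrogen abstraction from the ethoxy group), or may discriminate poorly between the two faces defined by the C7 methyl group. The fallback uses known chemistry and runs from 7 to 11, bypassing the four-membered ring. The same diene should close thermally as an intramolecular inverse-electron-demand hetero-Diels–Alder reaction of the 1-oxadiene O=C3–C4=C4a with the enol acetate (PhMe, 110 °C, or Yb(OTf)3 catalysis at rt). This gives the anomeric acetate 11 directly; 11 is then treated with 10 and Sc(OTf)3 as in step 7, and the route continues at 12. No new compound is formed.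

Step 8 (ester to alkenyl ketone). Under the strongly basic conditions the magnesium coumarin enolate may expel the C1–O2 oxygen (retro-oxa-Michael opening), after which the opened alkylidene chromandione takes up Grignard reagent. The hindered tetrasubstituted acrylate ester may also resist amidation. The fallback uses known chemistry and runs from 12 to 14. Neutral ester cleavage (Me3SnOH, 1,2-dichloroethane, 70 °C) gives (1R,4aS,7S,7aR)-1-(4-hydroxy-5-methyl-2-oxo-2H-chromen-3-yl)-4,7-dimethyl-1,4a,5,6,7,7a-hexahydrocyclopenta[c]pyran-3-carboxylic acid F4. Thioesterification (EtSH, EDC·HCl, DMAP, CH2Cl2) gives S-ethyl (1R,4aS,7S,7aR)-1-(4-hydroxy-5-methyl-2-oxo-2H-chromen-3-yl)-4,7-dimethyl-1,4a,5,6,7,7a-hexahydrocyclopenta[c]pyran-3-carbothioate F5. A Liebeskind–Srogl coupling of this thioester with 2-methylprop-1-enylboronic acid (Pd2(dba)3, tri(2-furyl)phosphine, monovalent copper thiophene-2-carboxylate Cu(O2CC4H3S), THF, 50 °C) should then deliver 14 under neutral conditions.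

**Further compounds**

F1 | step 7 | ethyl 2-[(1R,2S,5S)-7-hydroxy-2,6-dimethylbicyclo[3.2.0]heptan-6-yl]-2-oxoacetate (epimers at C6 and C7) | CCOC(=O)C(=O)C1(C)[C@H]2CC[C@H](C)[C@H]2C1O
F2 | step 7 | ethyl 3-[(1S,2R,3S)-2-formyl-3-methylcyclopentyl]-2-oxobutanoate (epimers at C3 of the chain) | CCOC(=O)C(=O)C(C)[C@H]1CC[C@H](C)[C@H]1C=O
F3 | step 7 | ethyl (4aS,7S,7aR)-1-hydroxy-4,7-dimethyl-1,4a,5,6,7,7a-hexahydrocyclopenta[c]pyran-3-carboxylate (anomers) | CCOC(=O)C1=C(C)[C@H]2CC[C@H](C)[C@H]2C(O)O1
F0 | step 5 | none | none
F4 | step 8 | (1R,4aS,7S,7aR)-1-(4-hydroxy-5-methyl-2-oxo-2H-chromen-3-yl)-4,7-dimethyl-1,4a,5,6,7,7a-hexahydrocyclopenta[c]pyran-3-carboxylic acid | OC(=O)C1=C(C)[C@H]2CC[C@H](C)[C@H]2[C@H](c2c(O)c3c(C)cccc3oc2=O)O1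
F5 | step 8 | S-ethyl (1R,4aS,7S,7aR)-1-(4-hydroxy-5-methyl-2-oxo-2H-chromen-3-yl)-4,7-dimethyl-1,4a,5,6,7,7a-hexahydrocyclopenta[c]pyran-3-carbothioate | CCSC(=O)C1=C(C)[C@H]2CC[C@H](C)[C@H]2[C@H](c2c(O)c3c(C)cccc3oc2=O)O1
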